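Atom labels follow the order of atoms in the target SMILES: C5 is the CH2OAc carbon on quaternary C6; ring A is C6–C7–C8–C13–C15–C18; the cage has apex C18, bridges C6, C19 and C24, and cyclopropane C20–C21–C22. The enabling feature is the C13 hydroxyl beside gem-dimethyl C15 beside ring-fusion C18, which is α to the C24 oxygen: the pattern left when an epoxide is opened at its tertiary carbon by a C24 enol silane.
Retrosynthesis: C24–OAc from solvolysis of the epimeric C24 sulfonate; C20–C21 and C20–C22 cut to a C20 diazoalkane and the C21=C22 enone; C18–C19 cut to an enolate allylation; C15–C18 cut to the C13–C15 epoxide and a 2-silyloxycyclopentadiene; C21=C22 cut to an aldol condensation; C8–C13 cut to an alkenyl Grignard addition; C6–C5 and C6–C7 cut to two alkylations of a valinol-derived bicyclic lactam.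
Forward: C6 and the C7–C8–C13–C15 chain are built on the lactam, the lactam is unmasked and closed to the cyclopentenone, ring A closes in the key step, C18 is allylated, and the cage is closed by an intramolecular diazoalkane cycloaddition with loss of N2; C24 adjustment and protecting-group exchange finish the route.
Stereochemistry: C6 from the lactam (second electrophile anti to the angular ethyl group); C8 from a CBS reduction; C13 from a Shi epoxidation; C18 from the tether-enforced cis ring fusion, kept on allylation; C20, C21 and C22 from the two-carbon tether; C24 from acetate capture of the nortricyclyl cation on its open face.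

Key step: step 13

Remark: the second alkylation of the bicyclic lactam enolate is assumed to occur opposite the angular ethyl group, and hydride and acetate are assumed to reach C24 of the cage from the side of the C19 methylene, the other side being covered by C7 of ring A.

Step 1
Reactants: 1 (R)-valinol; 2 4-oxohexanoic acid
Product: 3 (3R,7aS)-7a-ethyl-3-isopropyltetrahydropyrrolo[2,1-b]oxazol-5(6H)-one
Conditions: toluene, reflux, Dean–Stark trap
Reagents that add atoms: none
Why: Condensation of the amino alcohol with the γ-keto acid (N,O-acetal formation and lactamisation with azeotropic removal of water) should give the cis-fused bicyclic lactam with the angular ethyl and the isopropyl group on the same face.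

Step 2
Reactants: 3 bicyclic lactam; 4 allyl bromide
Product: 5 6-allyl derivative of 3 (both C6 epimers)
Conditions: LiN(iPr)2, THF, −78 °C; then 4, −78 → −20 °C
Reagents that add atoms: none
Why: Alkylation of the lactam lithium enolate with a reactive allylic halide is routine, and the epimer mixture is acceptable because C6 is planarised again in step 3.

Step 3
Reactants: 5 6-allyl lactam; 6 benzyl chloromethyl ether
Product: 7 (3R,6S,7aS)-6-allyl-6-(benzyloxymethyl)-7a-ethyl-3-isopropyltetrahydropyrrolo[2,1-b]oxazol-5(6H)-one
Conditions: LiN(iPr)2, THF, −78 °C; then 6, −78 °C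
Reagents that add atoms: none
Why: In this second enolate alkylation of the chiral bicyclic lactam the unhindered chloromethyl ether should enter opposite the angular ethyl group, which sets quaternary C6 as in the target.

Step 4
Reactants: 7 dialkylated lactam
Product: 9 lactam aldehyde (6-(2-oxoethyl) analogue of 7), via ozonide 8 (not isolated)
Conditions: O3, CH2Cl2, −78 °C; then Me2S, −78 °C → rt
Reagents that add atoms: ozone, [O-][O+]=O
Why: Ozonolysis with reductive work-up cleaves the only alkene of 7 to the C8 aldehyde and leaves the benzyl ether and the N,O-acetal untouched.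

Step 5
Reactants: 9 lactam aldehyde; 10 (2-methylprop-1-enyl)magnesium bromide
Product: 11 lactam allylic alcohol, 6-(2-hydroxy-4-methylpent-3-enyl) (both C8 epimers)
Conditions: THF, −78 °C; aq. NH4Cl
Reagents that add atoms: none
Why: Grignard 1,2-addition to the aldehyde is much faster than attack on the hindered tertiary lactam, and both C8 epimers are carried on because C8 is oxidised next.

Step 6
Reactants: 11 lactam allylic alcohol
Product: 12 lactam enone, 6-(4-methyl-2-oxopent-3-enyl)
Conditions: Dess–Martin periodinane, NaHCO3, CH2Cl2, 0 °C → rt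
Reagents that add atoms: none
Why: Dess–Martin oxidation of the secondary allylic alcohol under buffered conditions should give the β,β-dimethyl enone without double-bond migration.

Step 7
Reactants: 12 lactam enone
Product: 13 lactam (S)-allylic alcohol, 6-[(2S)-2-hydroxy-4-methylpent-3-enyl]
Conditions: (R)-Me-CBS oxazaborolidine ((R)-1-methyl-3,3-diphenyltetrahydro-1H,3H-pyrrolo[1,2-c][1,3,2]oxazaborole, cat.), catecholborane, toluene, −78 °C
Reagents that add atoms: none
Why: In this Corey–Bakshi–Shibata reduction the 2-methylpropenyl group acts as the large substituent, so the (R)-catalyst should deliver hydride to give the (S)-carbinol at C8, while the tertiary lactam is inert to catecholborane at this temperature.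

Step 8
Reactants: 13 lactam (S)-allylic alcohol; 14 benzyl bromide
Product: 15 lactam bis(benzyl ether), 6-[(2S)-2-benzyloxy-4-methylpent-3-enyl]-6-(benzyloxymethyl)
Conditions: NaH, Bu4NI (cat.), THF–DMF, 0 °C → rt
Reagents that add atoms: none
Why: Williamson etherification of the secondary alkoxide is safe here because the lactam has no enolisable position and no base-labile stereocentre.

Step 9
Reactants: 15 lactam bis(benzyl ether)
Product: 17 keto aldehyde, 2-(benzyloxymethyl)-2-[(2S)-2-benzyloxy-4-methylpent-3-enyl]-4-oxohexanal (C6 as in 15), via carbinolamine 16 (not isolated)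
Conditions: NaAlH2(OCH2CH2OMe)2, toluene, −20 → 0 °C; then 1 M aq. Bu4NH2PO4, EtOH, reflux
Reagents that add atoms: water, O
Why: Hydride reduction of the lactam carbonyl should stop at the carbinolamine, and buffered hydrolysis of the two aminal carbons then releases valinol and the γ-keto aldehyde, whose quaternary C6 cannot epimerise.

Step 10
Reactants: 17 keto aldehyde
Product: 19 (4R)-4-(benzyloxymethyl)-4-[(2S)-2-benzyloxy-4-methylpent-3-enyl]-2-methylcyclopent-2-en-1-one, via aldol adduct 18 (not isolated)
Conditions: KOH, EtOH, rt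
Reagents that add atoms: none
Why: In this intramolecular aldol condensation only the C22 enolate of the ethyl ketone can reach the non-enolisable aldehyde C21 through a five-membered ring, and E1cB dehydration gives the 2-methylcyclopentenone.

Step 11
Reactants: 19 cyclopentenone
Product: 20 epoxy enone, (4R)-4-(benzyloxymethyl)-4-{(2S)-2-benzyloxy-2-[(2S)-3,3-dimethyloxiran-2-yl]ethyl}-2-methylcyclopent-2-en-1-one
Conditions: ent-Shi ketone (1,2:4,5-di-O-isopropylidene-β-L-erythro-2,3-hexodiulo-2,6-pyranose, cat.), KHSO5 (Oxone), K2CO3, Bu4NHSO4, MeCN–CH2(OMe)2–aq. borate buffer, 0 °C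
Reagents that add atoms: potassium peroxymonosulfate, [K+].[O-]S(=O)(=O)OO
Why: In this Shi epoxidation the chiral dioxirane attacks only the electron-rich trisubstituted alkene (the enone is inert) through a spiro transition state, and the L-series ketone should give the (S)-epoxide at C13, erythro to the C8 benzyloxy group.

Step 12
Reactants: 20 epoxy enone
Product: 21 2-silyloxycyclopentadiene, the tert-butyldimethylsilyl dienol ether of 20 (C18=C24–OSi, C21=C22)
Conditions: LiN(iPr)2, THF, −78 °C; then TBSCl, DMPU, −78 → 0 °C
Reagents that add atoms: tert-butyldimethylsilyl chloride, CC(C)(C)[Si](C)(C)Cl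
Why: Kinetic deprotonation at C18, the only acidic position, and O-silylation give the cross-conjugated silyl dienol ether, which quaternary C6 protects from 1,5-hydrogen shifts, while the epoxide is inert to the amide base at low temperature.

Step 13
Reactants: 21 2-silyloxycyclopentadiene
Product: 22 cis-fused ring A–cyclopentenone, 5-benzyloxy-3a-(benzyloxymethyl)-6-hydroxy-2,7,7-trimethyl-3a,4,5,6,7,7a-hexahydroinden-1-one (C6, C8, C13 as in the target; H at C18 cis to the C5 arm)
Conditions: TiCl4, CH2Cl2, −78 °C; aq. NaHCO3
Reagents that add atoms: none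
Why: TiCl4 binds the epoxide oxygen (chelated by the C8 benzyloxy oxygen), the C15–O bond stretches toward the tertiary cation, and enol silane carbon C18 attacks C15 from the backside while the silyl group leaves as its chloride and the C24 ketone is restored. The closest known reaction type is the Lewis acid-promoted opening of epoxides by silyl enol ethers, as used to terminate epoxy-polyene cyclisations. Ring A closes by a 6-endo epoxide opening (enolexo for the nucleophile) through a chair with the C13 oxygen equatorial and the chelated C8 benzyloxy group axial. The new stereocentre C18 is fixed by the four-atom tether from C6, which can reach only the diene face that carries C7, so the ring fusion is cis; C8 and C13 pass through unchanged because the C13–O bond is never broken. The step needs opening at C15 and not at C13, which the tertiary gem-dimethyl carbon and the inductive pull of the C8 oxygen on C13 should secure, and attack through C18 only, which follows from the 2-silyloxydiene having no other enol-ether carbon.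

Step 14
Reactants: 22 ring A–cyclopentenone
Product: 23 C13 tert-butyldimethylsilyl ether of 22
Conditions: TBSOTf, 2,6-lutidine, CH2Cl2, −40 → 0 °C
Reagents that add atoms: tert-butyldimethylsilyl trifluoromethanesulfonate, CC(C)(C)[Si](C)(C)OS(=O)(=O)C(F)(F)F
Why: The silyl triflate silylates even the neopentyl-type secondary hydroxyl at C13, which must be masked before strong base, sulfonylation and acetylation.

Step 15
Reactants: 23 silyl ether; 4 allyl bromide
Product: 24 C18-allyl ketone (allyl on the face of the C5 arm, ring fusion cis)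
Conditions: KN(SiMe3)2, THF, −78 °C; then 4, −78 → 0 °C
Reagents that add atoms: none
Why: C18 carries the only enolisable hydrogen, and allylation of the potassium cross-conjugated enolate should occur on the face that keeps the two rings cis-fused, as is usual for ring-fusion alkylation of hydrindanone enolates; any O-allylated by-product is funnelled to the same ketone by Claisen rearrangement on warming.

Step 16
Reactants: 24 C18-allyl ketone
Product: 26 C20 aldehyde (C18–CH2–CHO), via ozonide 25 (not isolated)
Conditions: O3, CH2Cl2, −78 °C (Sudan Red 7B end point); then Me2S, −78 °C → rt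
Reagents that add atoms: ozone, [O-][O+]=O
Why: Ozonolysis with an indicator end point cleaves the isolated terminal alkene well before the hindered, electron-poor C21=C22 bond of the enone.

Step 17
Reactants: 26 C20 aldehyde
Product: 27 C20 tosylhydrazone
Conditions: TsNHNH2, MeOH, rt
Reagents that add atoms: 4-methylbenzenesulfonohydrazide, Cc1ccc(cc1)S(=O)(=O)NN
Why: Hydrazone condensation takes place at the aldehyde only, because the conjugated C24 ketone is flanked by quaternary C18.

Step 18
Reactants: 27 tosylhydrazone
Product: 30 nortricyclanone (C24 ketone; C5 and C8 benzyl ethers, C13 silyl ether), via diazoalkane 28 (not isolated), via pyrazoline 29 (not isolated)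
Conditions: NaH, THF, 0 °C; then toluene, 110 °C
Reagents that add atoms: none
Why: Bamford–Stevens fragmentation of the hydrazone salt gives the C20 diazoalkane, which should add across the electron-poor C21=C22 bond in an intramolecular 1,3-dipolar cycloaddition, and thermal loss of N2 from the strained acyl-substituted 1-pyrazoline closes the cyclopropane, with C20, C21 and C22 fixed by the two-carbon tether on the face of C19.

Step 19
Reactants: 30 nortricyclanone
Product: 31 C24 alcohol with the hydroxyl on the C6 side (C24 epimer of the target configuration)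
Conditions: LiAlH4, Et2O, 0 °C
Reagents that add atoms: none
Why: Hydride should reach the cage ketone from the side of the C19 methylene because the other side is covered by C7 of ring A (as in hydride reductions of 7-syn-substituted norbornanones), and a cyclopropyl ketone is reduced by LiAlH4 without ring opening.

Step 20
Reactants: 31 C24 alcohol
Product: 33 C24 acetate with the target configuration (acetoxy on the C19 side), via mesylate 32 (not isolated)
Conditions: Ms2O, Et3N, CH2Cl2, −30 °C; then KOAc, AcOH, −30 °C → rt
Reagents that add atoms: potassium acetate, CC(=O)[O-].[K+] (methanesulfonic anhydride, CS(=O)(=O)OS(C)(=O)=O, supplies only the sulfonyl group of 32)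
Why: The cyclopropylcarbinyl mesylate ionises readily to the bisected nortricyclyl cation, and in this buffered SN1 acetolysis acetate should add on the open C19 side, opposite the departing sulfonate, so C24 is inverted.

Step 21
Reactants: 33 C24 acetate
Product: 34 C5,C8-diol (C13 silyl ether and C24 acetate kept)
Conditions: H2 (1 atm), Pd/C, EtOAc, rt
Reagents that add atoms: none
Why: Hydrogenolysis removes both benzyl ethers under neutral conditions that leave the cyclopropane, the acetate and the silyl ether intact.

Step 22
Reactants: 34 diol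
Product: 35 C5,C8,C24-triacetate C13 silyl ether
Conditions: Ac2O, pyridine, DMAP (cat.), CH2Cl2, rt
Reagents that add atoms: acetic anhydride, CC(=O)OC(C)=O
Why: DMAP-catalysed acylation esterifies the primary C5 and secondary C8 hydroxyls while C13 remains protected.

Step 23
Reactants: 35 triacetate silyl ether
Product: 36 CNP0197219.1
Conditions: HF·pyridine, THF–pyridine, 0 °C → rt
Reagents that add atoms: none
Why: Desilylation with HF·pyridine is acidic enough to avoid migration of the C8 acetate to the freed C13 hydroxyl.

Compound list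
1 | (R)-valinol, (2R)-2-amino-3-methylbutan-1-ol | CC(C)[C@@H](N)CO | starting material
2 | 4-oxohexanoic acid | CCC(=O)CCC(=O)O | starting material
3 | (3R,7aS)-7a-ethyl-3-isopropyltetrahydropyrrolo[2,1-b]oxazol-5(6H)-one | CC[C@]12CCC(=O)N1[C@H](C(C)C)CO2 | intermediate
4 | allyl bromide | C=CCBr | starting material
5 | 6-allyl derivative of 3, both C6 epimers (centre left undefined) | CC[C@]12CC(CC=C)C(=O)N1[C@H](C(C)C)CO2 | intermediate
6 | benzyl chloromethyl ether | ClCOCc1ccccc1 | starting material
7 | (3R,6S,7aS)-6-allyl-6-(benzyloxymethyl)-7a-ethyl-3-isopropyltetrahydropyrrolo[2,1-b]oxazol-5(6H)-one | CC[C@]12C[C@](COCc3ccccc3)(CC=C)C(=O)N1[C@H](C(C)C)CO2 | intermediate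
8 | ozonide (1,2,4-trioxolane) of 7 | CC[C@]12C[C@](COCc3ccccc3)(CC4OCOO4)C(=O)N1[C@H](C(C)C)CO2 | intermediate (not isolated)
9 | lactam aldehyde, 6-(2-oxoethyl) analogue of 7 | CC[C@]12C[C@](COCc3ccccc3)(CC=O)C(=O)N1[C@H](C(C)C)CO2 | intermediate
10 | (2-methylprop-1-enyl)magnesium bromide | CC(C)=C[Mg]Br | starting material
11 | lactam allylic alcohol, 6-(2-hydroxy-4-methylpent-3-enyl), both C8 epimers | CC[C@]12C[C@](COCc3ccccc3)(CC(O)C=C(C)C)C(=O)N1[C@H](C(C)C)CO2 | intermediate
12 | lactam enone, 6-(4-methyl-2-oxopent-3-enyl) | CC[C@]12C[C@](COCc3ccccc3)(CC(=O)C=C(C)C)C(=O)N1[C@H](C(C)C)CO2 | intermediate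
13 | lactam (S)-allylic alcohol, 6-[(2S)-2-hydroxy-4-methylpent-3-enyl] | CC[C@]12C[C@](COCc3ccccc3)(C[C@H](O)C=C(C)C)C(=O)N1[C@H](C(C)C)CO2 | intermediate
14 | benzyl bromide | BrCc1ccccc1 | starting material
15 | lactam bis(benzyl ether), 6-[(2S)-2-benzyloxy-4-methylpent-3-enyl]-6-(benzyloxymethyl) | CC[C@]12C[C@](COCc3ccccc3)(C[C@H](OCc4ccccc4)C=C(C)C)C(=O)N1[C@H](C(C)C)CO2 | intermediate
16 | carbinolamine, 5-hydroxy compound from 15 (C5 of the lactam undefined) | CC[C@]12C[C@](COCc3ccccc3)(C[C@H](OCc4ccccc4)C=C(C)C)C(O)N1[C@H](C(C)C)CO2 | intermediate (not isolated)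
17 | keto aldehyde, 2-(benzyloxymethyl)-2-[(2S)-2-benzyloxy-4-methylpent-3-enyl]-4-oxohexanal | CCC(=O)C[C@](COCc1ccccc1)(C[C@H](OCc2ccccc2)C=C(C)C)C=O | intermediate
18 | aldol adduct, 3-hydroxy-2-methylcyclopentanone (new centres undefined) | CC1C(O)[C@@](COCc2ccccc2)(C[C@H](OCc3ccccc3)C=C(C)C)CC1=O | intermediate (not isolated)
19 | (4R)-4-(benzyloxymethyl)-4-[(2S)-2-benzyloxy-4-methylpent-3-enyl]-2-methylcyclopent-2-en-1-one | O=C1C[C@](COCc2ccccc2)(C[C@H](OCc3ccccc3)C=C(C)C)C=C1C | intermediate
20 | (4R)-4-(benzyloxymethyl)-4-{(2S)-2-benzyloxy-2-[(2S)-3,3-dimethyloxiran-2-yl]ethyl}-2-methylcyclopent-2-en-1-one | O=C1C[C@](COCc2ccccc2)(C[C@H](OCc3ccccc3)[C@@H]4OC4(C)C)C=C1C | intermediate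
21 | 2-(tert-butyldimethylsilyloxy)cyclopentadiene from 20 (key-step precursor) | CC(C)(C)[Si](C)(C)OC1=C[C@](COCc2ccccc2)(C[C@H](OCc3ccccc3)[C@@H]4OC4(C)C)C=C1C | intermediate
22 | cis-fused 5-benzyloxy-3a-(benzyloxymethyl)-6-hydroxy-2,7,7-trimethyl-3a,4,5,6,7,7a-hexahydroinden-1-one (key-step product) | O(Cc5ccccc5)C[C@]12C[C@H](OCc6ccccc6)[C@H](O)C(C)(C)[C@H]1C(=O)C(C)=C2 | intermediate
23 | C13 tert-butyldimethylsilyl ether of 22 | O(Cc5ccccc5)C[C@]12C[C@H](OCc6ccccc6)[C@H](O[Si](C)(C)C(C)(C)C)C(C)(C)[C@H]1C(=O)C(C)=C2 | intermediate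
24 | C18-allyl ketone (7a-allyl derivative of 23, rings cis-fused) | O(Cc5ccccc5)C[C@]12C[C@H](OCc6ccccc6)[C@H](O[Si](C)(C)C(C)(C)C)C(C)(C)[C@@]1(CC=C)C(=O)C(C)=C2 | intermediate
25 | ozonide (1,2,4-trioxolane) of 24 | O(Cc5ccccc5)C[C@]12C[C@H](OCc6ccccc6)[C@H](O[Si](C)(C)C(C)(C)C)C(C)(C)[C@@]1(CC7OCOO7)C(=O)C(C)=C2 | intermediate (not isolated)
26 | C20 aldehyde (7a-(2-oxoethyl) compound) | O(Cc5ccccc5)C[C@]12C[C@H](OCc6ccccc6)[C@H](O[Si](C)(C)C(C)(C)C)C(C)(C)[C@@]1(CC=O)C(=O)C(C)=C2 | intermediate
27 | C20 tosylhydrazone of 26 | O(Cc5ccccc5)C[C@]12C[C@H](OCc6ccccc6)[C@H](O[Si](C)(C)C(C)(C)C)C(C)(C)[C@@]1(CC=NNS(=O)(=O)c7ccc(C)cc7)C(=O)C(C)=C2 | intermediate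
28 | C20 diazoalkane (7a-(2-diazoethyl) compound) | O(Cc5ccccc5)C[C@]12C[C@H](OCc6ccccc6)[C@H](O[Si](C)(C)C(C)(C)C)C(C)(C)[C@@]1(CC=[N+]=[N-])C(=O)C(C)=C2 | intermediate (not isolated)
29 | 1-pyrazoline with C20–C21 bond and N=N bridge from C20 to C22 | O(Cc5ccccc5)C[C@]12C[C@H](OCc6ccccc6)[C@H](O[Si](C)(C)C(C)(C)C)C(C)(C)[C@]13C[C@@H]4[C@H]2[C@@](C)(N=N4)C3=O | intermediate (not isolated)
30 | nortricyclanone (C24 ketone, C5 and C8 benzyl ethers, C13 silyl ether) | O(Cc5ccccc5)C[C@]12C[C@H](OCc6ccccc6)[C@H](O[Si](C)(C)C(C)(C)C)C(C)(C)[C@]13C[C@@H]4[C@H]2[C@]4(C)C3=O | intermediate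
31 | C24 alcohol, hydroxyl on the C6 side (C24 epimer of the target configuration) | O(Cc5ccccc5)C[C@]12C[C@H](OCc6ccccc6)[C@H](O[Si](C)(C)C(C)(C)C)C(C)(C)[C@]13C[C@@H]4[C@H]2[C@]4(C)[C@@H]3O | intermediate
32 | C24 mesylate of 31 | O(Cc5ccccc5)C[C@]12C[C@H](OCc6ccccc6)[C@H](O[Si](C)(C)C(C)(C)C)C(C)(C)[C@]13C[C@@H]4[C@H]2[C@]4(C)[C@@H]3OS(C)(=O)=O | intermediate (not isolated)
33 | C24 acetate with the target configuration (C5 and C8 benzyl ethers, C13 silyl ether) | O(Cc5ccccc5)C[C@]12C[C@H](OCc6ccccc6)[C@H](O[Si](C)(C)C(C)(C)C)C(C)(C)[C@]13C[C@@H]4[C@H]2[C@]4(C)[C@H]3OC(C)=O | intermediate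
34 | C5,C8-diol (C13 silyl ether, C24 acetate) | OC[C@]12C[C@H](O)[C@H](O[Si](C)(C)C(C)(C)C)C(C)(C)[C@]13C[C@@H]4[C@H]2[C@]4(C)[C@H]3OC(C)=O | intermediate
35 | C5,C8,C24-triacetate C13 silyl ether | CC(=O)OC[C@]12C[C@H](OC(C)=O)[C@H](O[Si](C)(C)C(C)(C)C)C(C)(C)[C@]13C[C@@H]4[C@H]2[C@]4(C)[C@H]3OC(C)=O | intermediate
36 | CNP0197219.1 | CC(=O)OC[C@]12C[C@H](OC(C)=O)[C@H](O)C(C)(C)[C@]13C[C@@H]1[C@H]2[C@]1(C)[C@H]3OC(C)=O | target

Total step count: 23 steps. Longest linear sequence: 23 steps (from 1 and 2 to 36).

Steps most likely to fail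

Step 13. The titanium-bound epoxide may collapse by 1,2-hydride shift to a C13 ketone, or be intercepted by a benzyl ether oxygen, before C18 forms the bond to C15; the axial C8 benzyloxy group in the chair raises the barrier for the C–C closure.

Step 18. The diazoalkane may lose nitrogen to a carbene that shifts hydrogen to a vinyl group, or the pyrazoline may tautomerise instead of extruding N2. The fallback closes the cyclopropane with a sulfone carbanion and sets out from 26. NaBH4 in MeOH at −78 °C reduces the aldehyde only and gives primary alcohol F1; I2, PPh3 and imidazole give iodide F2; PhSO2Na in DMF gives phenyl sulfone F3. With KOtBu in DMSO–THF the C20 sulfonyl carbanion adds to C21 of the enone and the resulting C22 enolate expels benzenesulfinate from C20 (Michael addition followed by 1,3-elimination), and the route is rejoined at 30.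

Step 20. The nortricyclyl cation may be captured at C20 or C21 with opening of the cyclopropane to norbornenyl acetates, may undergo a skeletal shift, or may be captured with poor facial selectivity. The fallback avoids ionisation and sets out from 31. Meerwein–Ponndorf–Verley/Oppenauer equilibration (Al(OiPr)3, iPrOH, catalytic acetone, toluene, reflux) should enrich the less hindered C24-epimeric alcohol F4, which is separated while 31 is recycled. Acetylation of F4 with Ac2O, DMAP and pyridine, with retention at C24, rejoins the route at 33.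

Further compounds
F1 | step 18 | C20 primary alcohol from 26 | O(Cc5ccccc5)C[C@]12C[C@H](OCc6ccccc6)[C@H](O[Si](C)(C)C(C)(C)C)C(C)(C)[C@@]1(CCO)C(=O)C(C)=C2
F2 | step 18 | C20 iodide | O(Cc5ccccc5)C[C@]12C[C@H](OCc6ccccc6)[C@H](O[Si](C)(C)C(C)(C)C)C(C)(C)[C@@]1(CCI)C(=O)C(C)=C2
F3 | step 18 | C20 phenyl sulfone | O(Cc5ccccc5)C[C@]12C[C@H](OCc6ccccc6)[C@H](O[Si](C)(C)C(C)(C)C)C(C)(C)[C@@]1(CCS(=O)(=O)c7ccccc7)C(=O)C(C)=C2
F4 | step 20 | C24 alcohol with the hydroxyl on the C19 side (C24 epimer of 31) | O(Cc5ccccc5)C[C@]12C[C@H](OCc6ccccc6)[C@H](O[Si](C)(C)C(C)(C)C)C(C)(C)[C@]13C[C@@H]4[C@H]2[C@]4(C)[C@H]3O
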